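**Retrosynthetic overview**

1. Locants used throughout: ring C1 (bears the side chain), C2 (CH2), C3/C4 (oxirane, CH3 on C4), C5 and C6 (ester carbons); side chain C7 (=CH2), C8 (ester carbinol), C9, C10/C11 (oxirane). Target ⇐ Shi epoxidation of C10=C11 ⇐ angeloylation of O8 ⇐ C8 carbinol by Corey–Bakshi–Shibata reduction ⇐ C7–C8 bond by Nozaki–Hiyama–Kishi coupling of a C7 enol triflate with 4-methylpent-3-enal.
2. Enol triflate ⇐ C7 methyl ketone ⇐ MeLi opening of a bridged epoxy γ-lactone (O5–C7 lactone, 6-oxabicyclo[3.2.1]octan-7-one); the C3–C4 oxirane is installed on this bicycle by O6–H-directed exo epoxidation.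
3. Key disconnection C4–C5: the bicyclic lactone ⇐ open-chain (Z)-alkenyl iodide / aldehyde / N-acyloxazolidinone, by Ni/Cr ring closure (alkenyl C4 onto aldehyde C5) and, in the same flask, lactonisation of O5 onto C7 with loss of the auxiliary.
4. Enabling feature: the C3–C4 oxirane next to the C5 carbinol is a masked 2-methylcyclohex-2-enol (C4 = alkenyl nucleophile, C5 = aldehyde carbon), and O5 and the C1–C7 bond are cis-1,3 on the six-membered ring, so C7 at the carboxyl level can bridge to O5 as a γ-lactone that locks the ring, tells O5 from O6 and leaves one alkene face open.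
5. Open-chain precursor ⇐ auxiliary-controlled anti-aldol (C1–C6 bond) of an N-[(Z)-5-iodohex-4-enoyl]oxazolidinone with cinnamaldehyde, then oxidative cleavage. Ring order: carbocycle and lactone (step 7), ring oxirane (step 9), lactone opened (step 10), side-chain oxirane (step 18).

Key step: step 7

Remark: chromium intermediates are written as dichlorides without solvent ligands; 1, 5, 8, 24, angelic acid and angelic anhydride are taken as commercial; diol 12 is drawn as the diastereomer expected from osmylation anti to the silyloxy group, and its two carbinol centres are lost again in the same step.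

**Route**

Step 1
Reactants: 1 methyl 4-oxobutanoate
Product: 2 methyl (4Z)-5-iodohex-4-enoate
Conditions: EtPPh3I, n-BuLi, THF, 0 °C to rt; I2, −78 °C; NaN(SiMe3)2, −20 °C; then 1, −78 °C to rt
Reagents that add atoms: ethyltriphenylphosphonium iodide, CC[P+](c1ccccc1)(c1ccccc1)c1ccccc1.[I-]; iodine, II
Why: Stork–Zhao-type Wittig olefination, in which the α-iodo ylide Ph3P=C(I)CH3 formed in the flask should add to the aldehyde under kinetic control to give the (Z)-2-iodoalk-2-ene, the ester being inert at low temperature.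

Step 2
Reactants: 2 methyl (4Z)-5-iodohex-4-enoate
Product: 4 (4Z)-5-iodohex-4-enoic acid, via lithium (4Z)-5-iodohex-4-enoate 3 (not isolated)
Conditions: LiOH, THF/H2O, 0 °C to rt; then 1 M HCl
Reagents that add atoms: lithium hydroxide, [Li+].[OH-]
Why: Ester saponification, to which the alkenyl iodide is inert.

Step 3
Reactants: 4 (4Z)-5-iodohex-4-enoic acid; 5 (4R)-4-benzyl-1,3-oxazolidin-2-one
Product: 7 (4R)-4-benzyl-3-[(4Z)-5-iodohex-4-enoyl]-1,3-oxazolidin-2-one, via (4Z)-5-iodohex-4-enoic pivalic anhydride 6 (not isolated)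
Conditions: t-BuCOCl, Et3N, THF, −20 °C; then LiCl, 5, rt
Reagents that add atoms: none
Why: N-Acylation of the auxiliary through the mixed pivalic anhydride, which is attacked at its less hindered acyl carbon.

Step 4
Reactants: 7 (4R)-4-benzyl-3-[(4Z)-5-iodohex-4-enoyl]-1,3-oxazolidin-2-one; 8 (E)-cinnamaldehyde
Product: 10 (4R)-4-benzyl-3-[(2S,3S,4E)-3-hydroxy-2-[(2Z)-3-iodobut-2-en-1-yl]-5-phenylpent-4-enoyl]-1,3-oxazolidin-2-one, via O-trimethylsilyl ether 9 (not isolated)
Conditions: MgCl2 (10 mol%), Et3N, Me3SiCl, EtOAc, 23 °C; then CF3CO2H (cat.), MeOH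
Reagents that add atoms: none
Why: Magnesium-halide-catalysed anti-aldol of an N-acyloxazolidinone (Evans anti-aldol), in which the chelated Z-magnesium enolate should meet the non-enolisable enal on the face away from the benzyl group through a boat transition state, setting C1 and C6 anti, with silylation driving turnover.

Step 5
Reactants: 10 anti-aldol adduct
Product: 11 (4R)-4-benzyl-3-[(2S,3S,4E)-3-[(tert-butyldimethylsilyl)oxy]-2-[(2Z)-3-iodobut-2-en-1-yl]-5-phenylpent-4-enoyl]-1,3-oxazolidin-2-one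
Conditions: TBSOTf, 2,6-lutidine, CH2Cl2, −78 to 0 °C
Reagents that add atoms: tert-butyldimethylsilyl triflate, CC(C)(C)[Si](C)(C)OS(=O)(=O)C(F)(F)F
Why: Silyl ether formation under non-nucleophilic base, which should protect O6 without retro-aldol or epimerisation.

Step 6
Reactants: 11 silyl ether
Product: 13 (4R)-4-benzyl-3-[(2S,3R)-3-[(tert-butyldimethylsilyl)oxy]-2-[(2Z)-3-iodobut-2-en-1-yl]-4-oxobutanoyl]-1,3-oxazolidin-2-one, via vicinal diol 12 (not isolated)
Conditions: OsO4 (2 mol%), NaIO4, 2,6-lutidine, dioxane/H2O, rt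
Reagents that add atoms: osmium tetroxide, O=[Os](=O)(=O)=O; sodium periodate, [Na+].[O-]I(=O)(=O)=O
Why: Lemieux–Johnson oxidative cleavage, in which OsO4 should syn-dihydroxylate the electron-rich styryl double bond much faster than the electron-poor iodoalkene and periodate then cleaves the vicinal diol at once to unveil the C5 aldehyde, so that the facial selectivity of the osmylation is of no consequence.

Step 7
Reactants: 13 iodoalkenyl aldehyde imide
Product: 16 (1S,5R,8R)-8-[(tert-butyldimethylsilyl)oxy]-4-methyl-6-oxabicyclo[3.2.1]oct-3-en-7-one, via alkenylchromium dichloride 14 (not isolated), via ring-closed chromium alkoxide 15 (not isolated)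
Conditions: CrCl2 (6 equiv), NiCl2 (2 mol%), degassed DMSO (0.005 M), rt; then 45 °C; aqueous work-up
Reagents that add atoms: none
Why: Zerovalent nickel inserts into the C–I bond, the alkenyl group passes to chromium with retention of the Z geometry, and the trivalent alkenylchromium adds to the aldehyde to form the C4–C5 bond; the chromium alkoxide on C5 then attacks the exocyclic imide carbonyl C7 and expels the oxazolidinone, so that carbocycle formation, lactonisation and auxiliary removal happen in one flask. The closest precedents are intramolecular Nozaki–Hiyama–Kishi cyclisations of (Z)-2-iodoalkenyl aldehydes to 2-methylcyclohex-2-enols, Nozaki–Hiyama–Kishi/lactonisation sequences with ester acceptors, and alkoxide-triggered N-to-O acyl transfer of N-acyloxazolidinones. The six-membered ring should close by 6-exo-trig addition of the alkenyl carbon to the C=O group through a chair with the C1 acyl group and the C6 silyloxy group (trans, fixed in step 4) both equatorial, and the γ-lactone by 5-exo-trig acyl substitution after ring inversion to the conformer with O5 and C7 1,3-diaxial. The new stereocentre C5 should be controlled by the imide carbonyl, a good donor for trivalent chromium that holds the metal and its bound aldehyde oxygen on the face of C7, and by the equatorial preference of the chromium alkoxide; in addition only the C5 epimer with O5 cis to C7 can lactonise, so the bicyclic lactone is homogeneous at C5. The step needs chemoselective activation of the C–I bond (the only reducible group), retention of alkene geometry (alkenylchromium reagents are configurationally stable), cyclisation over oligomerisation (high dilution) and acyl transfer at the exocyclic carbonyl (five-membered transition state).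

Step 8
Reactants: 16 bicyclic lactone silyl ether
Product: 17 (1S,5R,8R)-8-hydroxy-4-methyl-6-oxabicyclo[3.2.1]oct-3-en-7-one
Conditions: HF·pyridine, pyridine, THF, 0 °C to rt
Reagents that add atoms: none
Why: Fluoride-mediated desilylation under buffered conditions, which should free O6–H and leave lactone and alkene untouched.

Step 9
Reactants: 17 hydroxy lactone
Product: 18 (1S,3S,4S,5S,8R)-3,4-epoxy-8-hydroxy-4-methyl-6-oxabicyclo[3.2.1]octan-7-one
Conditions: VO(acac)2 (5 mol%), t-BuOOH, CH2Cl2, 0 °C to rt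
Reagents that add atoms: tert-butyl hydroperoxide, CC(C)(C)OO
Why: Hydroxyl-directed vanadium-catalysed epoxidation, in which the hydroxyl on the one-carbon bridge lies syn to the C3=C4 double bond and should deliver the peroxide to the exo face, which is also the face away from the lactone bridge, setting C3 and C4 cis to O6 and trans to O5.

Step 10
Reactants: 18 epoxy hydroxy lactone
Product: 20 (1S,3S,4R,5S,6R)-1-acetyl-3,4-epoxy-4-methylcyclohexane-5,6-diol (target locants), via dilithium methyl hemiketalate 19 (not isolated)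
Conditions: MeLi (2.2 equiv), THF, −78 °C; aq. NH4Cl at −78 °C
Reagents that add atoms: methyllithium, [Li]C
Why: Mono-addition of an organolithium to a bridged lactone, whose tetrahedral lithium hemiketalate should persist at −78 °C and collapse only on protonation, giving the C7 methyl ketone and releasing O5–H (temporary lactone removed).

Step 11
Reactants: 20 keto diol
Product: 21 (1S,3S,4S,5S,6R)-1-acetyl-3,4-epoxy-4-methylcyclohexane-5,6-diyl bis[(2Z)-2-methylbut-2-enoate]
Conditions: angelic acid, 2,4,6-Cl3C6H2COCl, Et3N, PhMe, rt, filtered; then 20, NaHCO3, PhMe, 80 °C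
Reagents that add atoms: angelic acid, C/C=C(/C)C(=O)O
Why: Yamaguchi-type esterification with the angelic 2,4,6-trichlorobenzoic mixed anhydride without nucleophilic catalyst, which should acylate both secondary hydroxyls without Z-to-E isomerisation and without a strong base that would enolise the ketone towards C1.

Step 12
Reactants: 21 bis-angelate methyl ketone
Product: 23 (1S,3S,4S,5S,6R)-3,4-epoxy-4-methyl-1-[1-(trifluoromethanesulfonyloxy)ethenyl]cyclohexane-5,6-diyl bis[(2Z)-2-methylbut-2-enoate], via terminal potassium enolate 22 (not isolated)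
Conditions: KN(SiMe3)2, THF, −78 °C; PhNTf2, −78 to −20 °C; aq. NH4Cl
Reagents that add atoms: N-phenylbis(trifluoromethanesulfonimide), O=S(=O)(N(c1ccccc1)S(=O)(=O)C(F)(F)F)C(F)(F)F
Why: Kinetic enolisation of the methyl ketone at CH3 by a bulky amide and O-triflation of the terminal enolate, which cannot expel the β-acyloxy group on C6.

Step 13
Reactants: 24 4-methylpent-3-en-1-ol
Product: 25 4-methylpent-3-enal
Conditions: 1,1,1-triacetoxy-1,2-benziodoxol-3(1H)-one (DMP), pyridine, CH2Cl2, 0 °C; used at once as a solution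
Reagents that add atoms: none
Why: Dess–Martin oxidation under buffered, non-equilibrating conditions, which should give the β,γ-unsaturated aldehyde without migration of the double bond.

Step 14
Reactants: 23 enol triflate; 25 4-methylpent-3-enal
Product: 28 (1R,3S,4S,5S,6R)-3,4-epoxy-1-(3-hydroxy-6-methylhepta-1,5-dien-2-yl)-4-methylcyclohexane-5,6-diyl bis[(2Z)-2-methylbut-2-enoate] as both C8 epimers, via alkenylchromium dichloride 26 (not isolated), via chromium alkoxide 27 (not isolated)
Conditions: CrCl2 (5 equiv), NiCl2 (2 mol%), DMF, rt; aqueous work-up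
Reagents that add atoms: none
Why: Intermolecular Nozaki–Hiyama–Kishi coupling, in which nickel activates the enol triflate and the 1,1-disubstituted alkenylchromium adds chemoselectively to the aldehyde to form the C7–C8 bond, esters and oxirane being tolerated (C8 is not controlled here and is set in steps 15–16).

Step 15
Reactants: 28 allylic alcohols
Product: 29 (1R,3S,4S,5S,6R)-3,4-epoxy-4-methyl-1-(6-methyl-3-oxohepta-1,5-dien-2-yl)cyclohexane-5,6-diyl bis[(2Z)-2-methylbut-2-enoate]
Conditions: DMP, pyridine, CH2Cl2, 0 °C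
Reagents that add atoms: none
Why: Dess–Martin oxidation, which should converge both C8 epimers to the cross-conjugated enone under non-basic conditions that leave the skipped diene in place.

Step 16
Reactants: 29 enone
Product: 31 (1R,3S,4S,5S,6R)-3,4-epoxy-1-[(3S)-3-hydroxy-6-methylhepta-1,5-dien-2-yl]-4-methylcyclohexane-5,6-diyl bis[(2Z)-2-methylbut-2-enoate], via catechol borate ester 30 (not isolated)
Conditions: (R)-1-methyl-3,3-diphenyltetrahydro-1H,3H-pyrrolo[1,2-c][1,3,2]oxazaborole (20 mol%), catecholborane, PhMe, −78 °C; aqueous work-up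
Reagents that add atoms: none
Why: Corey–Bakshi–Shibata reduction, in which the α-branched alkenyl group acts as the large substituent so that the (R)-oxazaborolidine should give the (S)-carbinol at C8 under reagent control, catecholborane at −78 °C reducing 1,2 without hydroborating the alkenes.

Step 17
Reactants: 31 (S)-allylic alcohol
Product: 33 (1R,3S,4S,5S,6R)-3,4-epoxy-4-methyl-1-[(3S)-6-methyl-3-{[(2Z)-2-methylbut-2-enoyl]oxy}hepta-1,5-dien-2-yl]cyclohexane-5,6-diyl bis[(2Z)-2-methylbut-2-enoate], via lithium alkoxide 32 (not isolated)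
Conditions: LiN(SiMe3)2, THF, −78 °C; angelic anhydride, −78 to 0 °C; aq. NH4Cl
Reagents that add atoms: angelic anhydride, C/C=C(/C)C(=O)OC(=O)/C(C)=C\C
Why: Acylation of a lithium alkoxide with the anhydride, a stereoconservative angeloylation that avoids the amine catalysts known to isomerise angelates to tiglates.

Step 18
Reactants: 33 tris-angelate diene
Product: 34 CNP0258231.1 (target)
Conditions: 1,2:4,5-di-O-isopropylidene-β-D-erythro-2,3-hexodiulo-2,6-pyranose (30 mol%), KHSO5 (as 2KHSO5·KHSO4·K2SO4), K2CO3, Bu4NHSO4, MeCN/CH2(OMe)2/aq. Na2B4O7 buffer, 0 °C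
Reagents that add atoms: potassium peroxymonosulfate, [K+].[O-]S(=O)(=O)OO
Why: Shi epoxidation, in which the D-fructose-derived dioxirane should epoxidise the electron-rich trisubstituted C10=C11 bond through the spiro transition state to give the (R)-oxirane at C10, the 1,1-disubstituted alkene and the conjugated ester double bonds reacting much more slowly.

**Compound list**

1 | methyl 4-oxobutanoate | COC(=O)CCC=O | starting material
2 | methyl (4Z)-5-iodohex-4-enoate | COC(=O)CC/C=C(/C)I | intermediate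
3 | lithium (4Z)-5-iodohex-4-enoate | [Li+].[O-]C(=O)CC/C=C(/C)I | intermediate
4 | (4Z)-5-iodohex-4-enoic acid | OC(=O)CC/C=C(/C)I | intermediate
5 | (4R)-4-benzyl-1,3-oxazolidin-2-one | O=C1N[C@H](Cc2ccccc2)CO1 | starting material
6 | (4Z)-5-iodohex-4-enoic pivalic anhydride | CC(C)(C)C(=O)OC(=O)CC/C=C(/C)I | intermediate
7 | (4R)-4-benzyl-3-[(4Z)-5-iodohex-4-enoyl]-1,3-oxazolidin-2-one | O=C(CC/C=C(/C)I)N1[C@H](Cc2ccccc2)COC1=O | intermediate
8 | (E)-cinnamaldehyde | O=C/C=C/c1ccccc1 | starting material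
9 | O-trimethylsilyl ether of 10 | O=C(N1[C@H](Cc2ccccc2)COC1=O)[C@@H](C/C=C(/C)I)[C@@H](O[Si](C)(C)C)/C=C/c1ccccc1 | intermediate
10 | (4R)-4-benzyl-3-[(2S,3S,4E)-3-hydroxy-2-[(2Z)-3-iodobut-2-en-1-yl]-5-phenylpent-4-enoyl]-1,3-oxazolidin-2-one | O=C(N1[C@H](Cc2ccccc2)COC1=O)[C@@H](C/C=C(/C)I)[C@@H](O)/C=C/c1ccccc1 | intermediate
11 | O-tert-butyldimethylsilyl ether of 10 | O=C(N1[C@H](Cc2ccccc2)COC1=O)[C@@H](C/C=C(/C)I)[C@@H](O[Si](C)(C)C(C)(C)C)/C=C/c1ccccc1 | intermediate
12 | vicinal diol of 11: (4R)-4-benzyl-3-[(2S,3R,4S,5R)-3-[(tert-butyldimethylsilyl)oxy]-4,5-dihydroxy-2-[(2Z)-3-iodobut-2-en-1-yl]-5-phenylpentanoyl]-1,3-oxazolidin-2-one | O=C(N1[C@H](Cc2ccccc2)COC1=O)[C@@H](C/C=C(/C)I)[C@@H](O[Si](C)(C)C(C)(C)C)[C@@H](O)[C@H](O)c1ccccc1 | intermediate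
13 | (4R)-4-benzyl-3-[(2S,3R)-3-[(tert-butyldimethylsilyl)oxy]-2-[(2Z)-3-iodobut-2-en-1-yl]-4-oxobutanoyl]-1,3-oxazolidin-2-one | O=C(N1[C@H](Cc2ccccc2)COC1=O)[C@@H](C/C=C(/C)I)[C@@H](O[Si](C)(C)C(C)(C)C)C=O | intermediate
14 | (2Z)-3-(dichlorochromio)but-2-en-1-yl analogue of 13 (trivalent alkenylchromium) | O=C(N1[C@H](Cc2ccccc2)COC1=O)[C@@H](C/C=C(/C)[Cr](Cl)Cl)[C@@H](O[Si](C)(C)C(C)(C)C)C=O | intermediate
15 | dichlorochromium alkoxide of (4R)-4-benzyl-3-{[(1S,5R,6R)-6-[(tert-butyldimethylsilyl)oxy]-5-hydroxy-4-methylcyclohex-3-en-1-yl]carbonyl}-1,3-oxazolidin-2-one | O=C(N1[C@H](Cc2ccccc2)COC1=O)[C@H]3CC=C(C)[C@@H](O[Cr](Cl)Cl)[C@@H]3O[Si](C)(C)C(C)(C)C | intermediate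
16 | (1S,5R,8R)-8-[(tert-butyldimethylsilyl)oxy]-4-methyl-6-oxabicyclo[3.2.1]oct-3-en-7-one | O=C1[C@H]2CC=C(C)[C@@H](O1)[C@@H]2O[Si](C)(C)C(C)(C)C | intermediate
17 | (1S,5R,8R)-8-hydroxy-4-methyl-6-oxabicyclo[3.2.1]oct-3-en-7-one | O=C1[C@H]2CC=C(C)[C@@H](O1)[C@@H]2O | intermediate
18 | (1S,3S,4S,5S,8R)-3,4-epoxy-8-hydroxy-4-methyl-6-oxabicyclo[3.2.1]octan-7-one (oxirane syn to the 8-OH, anti to the lactone bridge) | O=C1[C@H]2C[C@@H]3O[C@]3(C)[C@@H](O1)[C@@H]2O | intermediate
19 | dilithium salt of the bridged methyl hemiketal formed from 18 and MeLi | CC1(O[Li])[C@H]2C[C@@H]3O[C@]3(C)[C@@H](O1)[C@@H]2O[Li] | intermediate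
20 | (1S,3S,4R,5S,6R)-1-acetyl-3,4-epoxy-4-methylcyclohexane-5,6-diol (target locants) | CC(=O)[C@H]1C[C@@H]2O[C@]2(C)[C@@H](O)[C@@H]1O | intermediate
21 | (1S,3S,4S,5S,6R)-1-acetyl-3,4-epoxy-4-methylcyclohexane-5,6-diyl bis[(2Z)-2-methylbut-2-enoate] | CC(=O)[C@H]1C[C@@H]2O[C@]2(C)[C@@H](OC(=O)/C(C)=C\C)[C@@H]1OC(=O)/C(C)=C\C | intermediate
22 | terminal potassium enolate of 21 | C=C(O[K])[C@H]1C[C@@H]2O[C@]2(C)[C@@H](OC(=O)/C(C)=C\C)[C@@H]1OC(=O)/C(C)=C\C | intermediate
23 | (1S,3S,4S,5S,6R)-3,4-epoxy-4-methyl-1-[1-(trifluoromethanesulfonyloxy)ethenyl]cyclohexane-5,6-diyl bis[(2Z)-2-methylbut-2-enoate] | C=C(OS(=O)(=O)C(F)(F)F)[C@H]1C[C@@H]2O[C@]2(C)[C@@H](OC(=O)/C(C)=C\C)[C@@H]1OC(=O)/C(C)=C\C | intermediate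
24 | 4-methylpent-3-en-1-ol | CC(C)=CCCO | starting material
25 | 4-methylpent-3-enal | CC(C)=CCC=O | intermediate
26 | 1-(dichlorochromio)ethenyl analogue of 23 (trivalent alkenylchromium) | C=C([Cr](Cl)Cl)[C@H]1C[C@@H]2O[C@]2(C)[C@@H](OC(=O)/C(C)=C\C)[C@@H]1OC(=O)/C(C)=C\C | intermediate
27 | dichlorochromium alkoxide of 28 | C=C(C(CC=C(C)C)O[Cr](Cl)Cl)[C@H]1C[C@@H]2O[C@]2(C)[C@@H](OC(=O)/C(C)=C\C)[C@@H]1OC(=O)/C(C)=C\C | intermediate
28 | (1R,3S,4S,5S,6R)-3,4-epoxy-1-(3-hydroxy-6-methylhepta-1,5-dien-2-yl)-4-methylcyclohexane-5,6-diyl bis[(2Z)-2-methylbut-2-enoate], both C8 epimers | C=C(C(O)CC=C(C)C)[C@H]1C[C@@H]2O[C@]2(C)[C@@H](OC(=O)/C(C)=C\C)[C@@H]1OC(=O)/C(C)=C\C | intermediate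
29 | (1R,3S,4S,5S,6R)-3,4-epoxy-4-methyl-1-(6-methyl-3-oxohepta-1,5-dien-2-yl)cyclohexane-5,6-diyl bis[(2Z)-2-methylbut-2-enoate] | C=C(C(=O)CC=C(C)C)[C@H]1C[C@@H]2O[C@]2(C)[C@@H](OC(=O)/C(C)=C\C)[C@@H]1OC(=O)/C(C)=C\C | intermediate
30 | catechol borate ester of 31 | C=C([C@H](CC=C(C)C)OB3Oc4ccccc4O3)[C@H]1C[C@@H]2O[C@]2(C)[C@@H](OC(=O)/C(C)=C\C)[C@@H]1OC(=O)/C(C)=C\C | intermediate
31 | (1R,3S,4S,5S,6R)-3,4-epoxy-1-[(3S)-3-hydroxy-6-methylhepta-1,5-dien-2-yl]-4-methylcyclohexane-5,6-diyl bis[(2Z)-2-methylbut-2-enoate] | C=C([C@H](CC=C(C)C)O)[C@H]1C[C@@H]2O[C@]2(C)[C@@H](OC(=O)/C(C)=C\C)[C@@H]1OC(=O)/C(C)=C\C | intermediate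
32 | lithium alkoxide of 31 | C=C([C@H](CC=C(C)C)O[Li])[C@H]1C[C@@H]2O[C@]2(C)[C@@H](OC(=O)/C(C)=C\C)[C@@H]1OC(=O)/C(C)=C\C | intermediate
33 | (1R,3S,4S,5S,6R)-3,4-epoxy-4-methyl-1-[(3S)-6-methyl-3-{[(2Z)-2-methylbut-2-enoyl]oxy}hepta-1,5-dien-2-yl]cyclohexane-5,6-diyl bis[(2Z)-2-methylbut-2-enoate] | C=C([C@H](CC=C(C)C)OC(=O)/C(C)=C\C)[C@H]1C[C@@H]2O[C@]2(C)[C@@H](OC(=O)/C(C)=C\C)[C@@H]1OC(=O)/C(C)=C\C | intermediate
34 | CNP0258231.1: (2S)-1-[(2R)-3,3-dimethyloxiran-2-yl]-3-[(1R,3S,4S,5S,6R)-3,4-epoxy-4-methyl-5,6-bis{[(2Z)-2-methylbut-2-enoyl]oxy}cyclohexyl]but-3-en-2-yl (2Z)-2-methylbut-2-enoate | C=C([C@H](C[C@H]1OC1(C)C)OC(=O)/C(C)=C\C)[C@H]1C[C@@H]2O[C@]2(C)[C@@H](OC(=O)/C(C)=C\C)[C@@H]1OC(=O)/C(C)=C\C | target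

**Totals and risks**

Total step count: 18. Longest linear sequence: 17 steps (steps 1–12 and 14–18; step 13 is a one-step side branch).

Steps most likely to fail:

1. Step 7: the alkenyl transfer may show poor facial selectivity at the aldehyde carbon, and acyl transfer from the trivalent chromium alkoxide to the imide may be sluggish. The fallback sets out from 13 and comes back at 16, and sets C5 by hydride reduction instead of by C–C bond formation. The Ni/Cr cyclisation is run at rt without the heating stage and the C5-epimeric cyclohexenol imides F1 are isolated. Oxidation with the triacetoxy periodinane gives the cyclohexenone imide F2. Luche reduction (NaBH4, CeCl3·7H2O, MeOH, −78 °C) should give, by axial hydride delivery, the equatorial alcohol F3 with O5 cis to the acyl group. DBU in CH2Cl2 should then induce lactonisation to 16 with release of 5.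

2. Step 10: a second methyl addition after early collapse of the tetrahedral adduct, or retro-aldol cleavage of the β-alkoxide, may compete. The fallback sets out from 18 and comes back at 20. Aminolysis of the lactone with MeNH(OMe)·HCl and iPrMgCl (THF, −20 °C) gives the Weinreb amide F4. MeMgBr (THF, 0 °C) then gives 20, because the chelated tetrahedral adduct cannot take up a second methyl group.

3. Step 14: the β,γ-unsaturated aldehyde may isomerise into conjugation, and nickel insertion into the hindered enol triflate may be slow. The fallback sets out from 23 and comes back at 31, bypassing steps 14–16, and builds C8 by reagent-controlled allylation. Formylation of 23 (Pd(PPh3)4, CO 1 atm, Bu3SnH, THF, 50 °C) gives the enal F5. Allylboration with B-allyldiisopinocampheylborane prepared from (+)-α-pinene (Et2O, −78 °C; NaBO3 work-up) should give the (S)-homoallylic alcohol F6. Cross-metathesis of F6 with 2-methyl-2-butene (second-generation Grubbs catalyst, RuCl2(=CHPh)(H2IMes)(PCy3), CH2Cl2, 40 °C) converts the terminal vinyl group into the prenyl terminus and gives 31.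

**Further compounds**

F1 | step 7 | (4R)-4-benzyl-3-{[(1S,6R)-6-[(tert-butyldimethylsilyl)oxy]-5-hydroxy-4-methylcyclohex-3-en-1-yl]carbonyl}-1,3-oxazolidin-2-one, both C5 epimers | O=C(N1[C@H](Cc2ccccc2)COC1=O)[C@H]3CC=C(C)C(O)[C@@H]3O[Si](C)(C)C(C)(C)C
F2 | step 7 | (4R)-4-benzyl-3-{[(1S,6R)-6-[(tert-butyldimethylsilyl)oxy]-4-methyl-5-oxocyclohex-3-en-1-yl]carbonyl}-1,3-oxazolidin-2-one | O=C(N1[C@H](Cc2ccccc2)COC1=O)[C@H]3CC=C(C)C(=O)[C@@H]3O[Si](C)(C)C(C)(C)C
F3 | step 7 | (4R)-4-benzyl-3-{[(1S,5R,6R)-6-[(tert-butyldimethylsilyl)oxy]-5-hydroxy-4-methylcyclohex-3-en-1-yl]carbonyl}-1,3-oxazolidin-2-one | O=C(N1[C@H](Cc2ccccc2)COC1=O)[C@H]3CC=C(C)[C@@H](O)[C@@H]3O[Si](C)(C)C(C)(C)C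
F4 | step 10 | (1S,3S,4R,5S,6R)-3,4-epoxy-5,6-dihydroxy-N-methoxy-N,4-dimethylcyclohexane-1-carboxamide (target locants) | CON(C)C(=O)[C@H]1C[C@@H]2O[C@]2(C)[C@@H](O)[C@@H]1O
F5 | step 14 | (1R,3S,4S,5S,6R)-3,4-epoxy-4-methyl-1-(3-oxoprop-1-en-2-yl)cyclohexane-5,6-diyl bis[(2Z)-2-methylbut-2-enoate] | C=C(C=O)[C@H]1C[C@@H]2O[C@]2(C)[C@@H](OC(=O)/C(C)=C\C)[C@@H]1OC(=O)/C(C)=C\C
F6 | step 14 | (1R,3S,4S,5S,6R)-3,4-epoxy-1-[(3S)-3-hydroxyhexa-1,5-dien-2-yl]-4-methylcyclohexane-5,6-diyl bis[(2Z)-2-methylbut-2-enoate] | C=C([C@H](CC=C)O)[C@H]1C[C@@H]2O[C@]2(C)[C@@H](OC(=O)/C(C)=C\C)[C@@H]1OC(=O)/C(C)=C\C
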